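**Retrosynthetic overview**
1. Ring C is not taken from a terpene. It comes from the arene 4-isopropylphenol 1, hydrogenated to the mirror-symmetric ketone 2, whose two enantiotopic α-CH2 groups are told apart in a one-flask chiral-amide deprotonation/dehydrogenation (enolate 3) to give (R)-cryptone 4. This sets C4.
2. Rings A and B are bought already joined as C2-symmetric magnolol 5. Mono-iodination (6) and MOM protection (7) mark the one ortho carbon that will carry ring C.
3. Aryl–C3 bond: I/Mg exchange on 7 (Grignard 8), copper-catalysed conjugate addition to 4 anti to the isopropyl group (sets C3), and trapping of enolate 9 as enol triflate 10.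
4. C1–CH3 bond: iron-catalysed coupling of 10 with MeMgBr (11), then MOM removal gives the target 12.
5. Ring order: A and B are preformed (5); C is preformed as an arene (1), dearomatised, desymmetrised, then joined. No ring closure is needed.

Assumption: lithium (R,R)-bis(1-phenylethyl)amide is taken to give the (S)-enolate 3, from recalled precedent with 4-alkylcyclohexanones; if the rotation of 4 shows the other sense, the (S,S)-amide is used.

**Step 1**
Reactants: 1 4-isopropylphenol
Product: 2 4-isopropylcyclohexanone
Conditions: H2 (10 bar), 5% Pd/C, AlCl3 (10 mol%), CH2Cl2, 50 °C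
Reagents that add atoms: none
Why: Heterogeneous partial hydrogenation of a phenol (dearomatisation) stops at the ketone because the Lewis acid binds the carbonyl and blocks over-reduction, giving the achiral mirror-symmetric ketone by addition of 2 H2 with no co-product and no stereocentre.

**Step 2**
Reactants: 2 4-isopropylcyclohexanone
Product: 4 (R)-cryptone [(R)-4-(propan-2-yl)cyclohex-2-en-1-one], via lithium enolate 3 (not isolated)
Conditions: bis[(R)-1-phenylethyl]amine (1.2 equiv), n-BuLi (1.15 equiv), LiCl (0.6 equiv), THF, −78 °C; add 2, 30 min; then PhS(Cl)=N-t-Bu (1.3 equiv), −78 °C, 1 h; aq. NH4Cl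
Reagents that add atoms: none
Why: Proposed new method: the C2-symmetric chiral lithium amide removes one of the two enantiotopic axial α-protons (closest known type: chiral-base desymmetrisation of 4-alkylcyclohexanones with silyl trapping, LiCl keeping the ee under external quench), and the resulting (S)-enolate is dehydrogenated in the same flask by Mukaiyama's N-tert-butylbenzenesulfinimidoyl chloride (S-attack at C2, then syn-elimination across C2–C3, as known for LDA-derived enolates), so the C=C forms on one side only and the prochiral C4 becomes the (R)-stereocentre.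

**Step 3**
Reactants: 5 magnolol (5,5'-diallylbiphenyl-2,2'-diol)
Product: 6 5,5'-diallyl-3-iodobiphenyl-2,2'-diol
Conditions: I2 (1.0 equiv, slow addition), NaHCO3 (1.2 equiv), THF/H2O 1:1, 0 °C
Reagents that add atoms: iodine, [I][I]
Why: Electrophilic aromatic iodination of the mono-phenoxide is selective because the first pKa of a 2,2'-biphenol (about 8) lies far below the second (about 13), so only one ring is activated, and after iodination the charge stays on the iodinated, fully blocked ring, which breaks the C2 symmetry better than statistically while the allyl groups cannot compete with a phenoxide for I2.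

**Step 4**
Reactants: 6 5,5'-diallyl-3-iodobiphenyl-2,2'-diol
Product: 7 5,5'-diallyl-3-iodo-2,2'-bis(methoxymethoxy)biphenyl
Conditions: NaH (2.5 equiv), MOMCl (2.5 equiv), THF/DMF, 0 °C → rt
Reagents that add atoms: chloromethyl methyl ether (MOMCl), COCCl
Why: Williamson-type O-alkylation of both sodium phenoxides gives acetal protection that survives Grignard and copper chemistry and later chelates the ortho-magnesium centre.

**Step 5**
Reactants: 7 5,5'-diallyl-3-iodo-2,2'-bis(methoxymethoxy)biphenyl; 4 (R)-cryptone
Product: 10 (3R,4R)-3-[5,5'-diallyl-2,2'-bis(methoxymethoxy)biphenyl-3-yl]-4-(propan-2-yl)cyclohex-1-en-1-yl trifluoromethanesulfonate, via arylmagnesium chloride 8 (not isolated), via chloromagnesium enolate 9 (not isolated)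
Conditions: 7 (1.15 equiv), iPrMgCl·LiCl (1.2 equiv), THF, −20 °C, 1 h; CuBr·SMe2 (10 mol%), −78 °C; add 4, −78 → −40 °C; Comins' reagent (1.3 equiv), −78 °C → rt
Reagents that add atoms: Comins' reagent [N-(5-chloropyridin-2-yl)bis(trifluoromethanesulfonyl)imide], O=S(=O)(N(c1ccc(Cl)cn1)S(=O)(=O)C(F)(F)F)C(F)(F)F
Why: Knochel-type I/Mg exchange (which, unlike directed lithiation, leaves the acidic allyl-benzylic C–H bonds alone) is followed by copper-catalysed conjugate addition in which the aryl group enters C3 anti to the C4 isopropyl group (axial attack on the half-chair, trans expected above 15:1), so the (3R) centre is set by the (4R) centre, and O-triflation of the regiodefined magnesium enolate fixes the double bond at C1=C2.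

**Step 6**
Reactants: 10 the enol triflate
Product: 11 5,5'-diallyl-2,2'-bis(methoxymethoxy)-3-[(1R,6R)-3-methyl-6-(propan-2-yl)cyclohex-2-en-1-yl]biphenyl
Conditions: MeMgBr (1.5 equiv), Fe(acac)3 (5 mol%), THF/NMP, −30 → 0 °C
Reagents that add atoms: methylmagnesium bromide, C[Mg]Br
Why: Iron-catalysed (Kochi–Fürstner type) cross-coupling of the alkenyl triflate with MeMgBr replaces OTf by CH3 without moving the double bond or touching either stereocentre, and MOM ethers and allyl groups are inert in the short reaction at low temperature.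

**Step 7**
Reactants: 11 the bis-MOM ether
Product: 12 5,5'-diallyl-3-[(1R,6R)-3-methyl-6-(propan-2-yl)cyclohex-2-en-1-yl]biphenyl-2,2'-diol (CNP0249009.2)
Conditions: ZnBr2 (2 equiv), n-PrSH (4 equiv), CH2Cl2, 0 °C, 10 min; aq. NaHCO3
Reagents that add atoms: none
Why: Lewis acid/soft-nucleophile acetal cleavage (ZnBr2 activates the MOM oxygen and the thiol traps the methoxymethyl cation) frees both phenols within minutes without the Brønsted acid that could cyclise the ortho phenol onto the trisubstituted alkene or move the allyl double bonds, and no stereocentre is affected.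

**Compound list**
1 | 4-isopropylphenol | CC(C)c1ccc(O)cc1 | starting material
2 | 4-isopropylcyclohexanone | CC(C)C1CCC(=O)CC1 | intermediate
3 | lithium (4S)-4-(propan-2-yl)cyclohex-1-en-1-olate | [Li]OC1=CC[C@@H](C(C)C)CC1 | intermediate
4 | (R)-cryptone, (4R)-4-(propan-2-yl)cyclohex-2-en-1-one | O=C1C=C[C@@H](C(C)C)CC1 | intermediate
5 | magnolol, 5,5'-diallylbiphenyl-2,2'-diol | C=CCc1ccc(O)c(-c2cc(CC=C)ccc2O)c1 | starting material
6 | 5,5'-diallyl-3-iodobiphenyl-2,2'-diol | C=CCc1ccc(O)c(-c2cc(CC=C)cc(I)c2O)c1 | intermediate
7 | 5,5'-diallyl-3-iodo-2,2'-bis(methoxymethoxy)biphenyl | C=CCc1ccc(OCOC)c(-c2cc(CC=C)cc(I)c2OCOC)c1 | intermediate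
8 | [5,5'-diallyl-2,2'-bis(methoxymethoxy)biphenyl-3-yl]magnesium chloride (LiCl complex) | C=CCc1ccc(OCOC)c(-c2cc(CC=C)cc([Mg]Cl)c2OCOC)c1 | intermediate
9 | chloromagnesium (3R,4R)-3-[5,5'-diallyl-2,2'-bis(methoxymethoxy)biphenyl-3-yl]-4-(propan-2-yl)cyclohex-1-en-1-olate | C=CCc1ccc(OCOC)c(-c2cc(CC=C)cc([C@H]3C=C(O[Mg]Cl)CC[C@@H]3C(C)C)c2OCOC)c1 | intermediate
10 | (3R,4R)-3-[5,5'-diallyl-2,2'-bis(methoxymethoxy)biphenyl-3-yl]-4-(propan-2-yl)cyclohex-1-en-1-yl trifluoromethanesulfonate | C=CCc1ccc(OCOC)c(-c2cc(CC=C)cc([C@H]3C=C(OS(=O)(=O)C(F)(F)F)CC[C@@H]3C(C)C)c2OCOC)c1 | intermediate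
11 | 5,5'-diallyl-2,2'-bis(methoxymethoxy)-3-[(1R,6R)-3-methyl-6-(propan-2-yl)cyclohex-2-en-1-yl]biphenyl | C=CCc1ccc(OCOC)c(-c2cc(CC=C)cc([C@H]3C=C(C)CC[C@@H]3C(C)C)c2OCOC)c1 | intermediate
12 | 5,5'-diallyl-3-[(1R,6R)-3-methyl-6-(propan-2-yl)cyclohex-2-en-1-yl]biphenyl-2,2'-diol (trans) | C=CCc1ccc(O)c(-c2cc(CC=C)cc([C@H]3C=C(C)CC[C@@H]3C(C)C)c2O)c1 | target

**Totals**
Total step count: 7.
Longest linear sequence: 5 steps (1 → 2 → 4 → 10 → 11 → 12, or equally 5 → 6 → 7 → 10 → 11 → 12).

**Three steps most likely to fail**

Step 2 (one-flask desymmetrising dehydrogenation). The sulfinimidoyl chloride may be partly consumed by the hindered amine, and the ee under external quench may stay near 85%. The fallback sets out from 2 and comes back at 4. The same lithium amide is used under internal quench (TMSCl present from the start, LiCl, THF, −100 °C) to give the isolable silyl enol ether (S)-trimethyl{[4-(propan-2-yl)cyclohex-1-en-1-yl]oxy}silane F1. After a pentane/NaHCO3 work-up, F1 is dehydrogenated in a separate Saegusa–Ito oxidation (Pd(OAc)2, MeCN, 23 °C) to 4. This swaps the sulfur-based enolate oxidation for a palladium enolate/β-hydride elimination on a purified, configurationally stable intermediate. In either case the ee of 4 (expected 85–90%) is carried through to 12, so full enantiopurity would need preparative chiral SFC at 11 or 12.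

Step 3 (mono-iodination of magnolol). Di-iodination or a slow reaction of I2 with the allyl groups could lower the yield. The fallback sets out from 5 and comes back at 7. Magnolol is first mono-protected through its mono-anion (K2CO3 1.0 equiv, MOMCl 1.0 equiv, acetone, 0 °C) to give 5,5'-diallyl-2'-(methoxymethoxy)biphenyl-2-ol F2; the product is several pKa units less acidic than magnolol, so it is not protected a second time. Only the ring with the free OH can then form a phenoxide, and it is iodinated (I2, NaHCO3, THF/H2O) to 5,5'-diallyl-3-iodo-2'-(methoxymethoxy)biphenyl-2-ol F3. The second MOM group (NaH, MOMCl) then gives 7. Here the symmetry is broken at oxygen rather than at carbon.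

Step 5 (exchange, conjugate addition, triflation). The ortho-OMOM aryl group may add slowly, and the magnesium enolate may triflate sluggishly. The fallback sets out from 7 and 4 and comes back at 10. Grignard 8 is made as before, but the copper-catalysed addition to 4 is run with TMSCl (2 equiv) in THF at −78 °C. The addition is then silyl-accelerated and the enolate is trapped at once as the isolable silyl enol ether {[(3R,4R)-3-[5,5'-diallyl-2,2'-bis(methoxymethoxy)biphenyl-3-yl]-4-(propan-2-yl)cyclohex-1-en-1-yl]oxy}trimethylsilane F4. In a separate operation, CsF and PhNTf2 in DME at 23 °C release the enolate regiospecifically and convert it to 10.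

**Further compounds**
F1 | step 2 | (S)-trimethyl{[4-(propan-2-yl)cyclohex-1-en-1-yl]oxy}silane | C[Si](C)(C)OC1=CC[C@@H](C(C)C)CC1
F2 | step 3 | 5,5'-diallyl-2'-(methoxymethoxy)biphenyl-2-ol | C=CCc1ccc(OCOC)c(-c2cc(CC=C)ccc2O)c1
F3 | step 3 | 5,5'-diallyl-3-iodo-2'-(methoxymethoxy)biphenyl-2-ol | C=CCc1ccc(OCOC)c(-c2cc(CC=C)cc(I)c2O)c1
F4 | step 5 | {[(3R,4R)-3-[5,5'-diallyl-2,2'-bis(methoxymethoxy)biphenyl-3-yl]-4-(propan-2-yl)cyclohex-1-en-1-yl]oxy}trimethylsilane | C=CCc1ccc(OCOC)c(-c2cc(CC=C)cc([C@H]3C=C(O[Si](C)(C)C)CC[C@@H]3C(C)C)c2OCOC)c1
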